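Assumption: the target has no stereocentre and no stereogenic double bond, so the given SMILES describes one achiral compound and no step has to control configuration.

**Retrosynthetic overview**
- Disconnect the C2–C3 bond of the acyl chain of target 8 into an acetate α-cation (enolonium) synthon and a docosyl nucleophile; both carbons are normally donor carbons.
- The enolonium equivalent is 2-phenylethyl bromoacetate 3, with the ester already in place; the nucleophile is B-docosyl-9-BBN 5, made in the flask from 1-docosene 4.
- 3 comes from 2-phenylethanol 1 and bromoacetyl bromide 2.
- No ring is formed; the benzene ring is bought with 1.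

**Step 1**
Reactants: 1 2-phenylethanol; 2 bromoacetyl bromide
Product: 3 2-phenylethyl bromoacetate
Conditions: 2 (1.1 equiv), NaHCO3 (2 equiv), MeCN, 0 °C to rt, 2 h
Reagents that add atoms: none
Why: O-acylation of a primary alcohol by an acyl bromide (nucleophilic acyl substitution), which is far faster at the acyl carbon than SN2 at the CH2Br carbon, with a heterogeneous base that cannot be alkylated by the product; no stereocentre is formed.

**Step 2**
Reactants: 4 1-docosene; 3 2-phenylethyl bromoacetate
Product: 8 2-phenylethyl tetracosanoate, via B-docosyl-9-BBN 5 (not isolated), via bromo ate complex 6 (not isolated), via alpha-boryl ester 7 (not isolated)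
Conditions: 9-BBN (0.5 M in THF, 1.05 equiv), THF, 0 °C to rt, 4 h; then 3 (1.0 equiv), potassium 2,6-di-tert-butylphenoxide (1.05 equiv, made in THF from 2,6-di-tert-butylphenol and KOtBu), 0 °C to rt, 2 h; aq NH4Cl work-up; chromatography, then recrystallisation from acetone
Reagents that add atoms: none
Why: Anti-Markovnikov hydroboration places boron on the terminal carbon of 4, then Brown α-alkylation of an α-bromo ester with a B-alkyl-9-BBN follows: the hindered, non-nucleophilic phenoxide forms the bromo enolate of 3, boron traps it as ate complex 6, the primary docosyl group migrates from boron to carbon with loss of bromide (1,2-metallate shift, exocyclic group migrating in preference to the bicyclic B–C bonds), and the phenol protonates α-boryl ester 7, so the bromoacetate acts as an acetate enolonium equivalent and the product has no stereocentre.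

**Compound list**
1 | 2-phenylethanol | OCCc1ccccc1 | starting material
2 | bromoacetyl bromide | O=C(Br)CBr | starting material
3 | 2-phenylethyl bromoacetate | O=C(CBr)OCCc1ccccc1 | intermediate
4 | 1-docosene | CCCCCCCCCCCCCCCCCCCCC=C | starting material
5 | 9-docosyl-9-borabicyclo[3.3.1]nonane (B-docosyl-9-BBN; not isolated) | CCCCCCCCCCCCCCCCCCCCCCB1C2CCCC1CCC2 | intermediate
6 | potassium 9-[1-bromo-2-oxo-2-(2-phenylethoxy)ethyl]-9-docosyl-9-boratabicyclo[3.3.1]nonane (ate complex, racemic at the CHBr carbon; not isolated) | [K+].CCCCCCCCCCCCCCCCCCCCCC[B-]1(C(Br)C(=O)OCCc2ccccc2)C2CCCC1CCC2 | intermediate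
7 | 2-phenylethyl 2-(9-borabicyclo[3.3.1]nonan-9-yl)tetracosanoate (racemic at C2; not isolated) | CCCCCCCCCCCCCCCCCCCCCCC(B1C2CCCC1CCC2)C(=O)OCCc1ccccc1 | intermediate
8 | 2-phenylethyl tetracosanoate (phenylethyl n-tetracosanoate; achiral) | CCCCCCCCCCCCCCCCCCCCCCCC(=O)OCCc1ccccc1 | target

**Totals**
Total step count: 2. Longest linear sequence: 2 steps (1 → 3 → 8); 4 joins in step 2.

**Steps most likely to fail**
The route has only two steps, so both are ranked and there is no third.

Most likely to fail is step 2, in its alkylation stage. The risks are Darzens-type self-condensation of the bromo enolate of 3 before boron traps it, base attack on the phenethyl ester, and incomplete migration. The fallback keeps the same C2–C3 disconnection and the same α-halo ester as the electrophilic acetate carbon, but makes the bond by a radical chain with no base and no boron ate complex. It sets out from 3 and 4 and comes back to the route at 8. Halide exchange on 3 (NaI, acetone, rt) gives 2-phenylethyl iodoacetate F1. Iodine atom-transfer radical addition of F1 to 4 (Et3B 0.2 equiv, trace air, hexane, rt) lets the electrophilic α-ester radical add to the terminal alkene carbon and gives racemic 2-phenylethyl 4-iodotetracosanoate F2. F2 is reduced in the same flask at rt (Bu3SnH 1.2 equiv, fresh Et3B/air) to 8. It is kept cold and reduced without delay, because warming could close it to the γ-lactone.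

Second is step 1. The risks are loss of 2 to moisture and a sluggish heterogeneous reaction that leaves 1, which would then quench the borane in step 2. The fallback sets out from 1 and comes back at 3, with no new compound on the way. It is an acid-catalysed azeotropic Fischer esterification of 1 with bromoacetic acid (1.2 equiv, TsOH·H2O 5 mol %, toluene, Dean–Stark, reflux), driven by water removal and run without base or acyl halide.

**Further compounds**
F1 | step 2 | 2-phenylethyl iodoacetate | O=C(CI)OCCc1ccccc1
F2 | step 2 | 2-phenylethyl 4-iodotetracosanoate (racemic) | CCCCCCCCCCCCCCCCCCCCC(I)CCC(=O)OCCc1ccccc1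
F0 | step 1 | none | none
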